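**Retrosynthetic overview**
1. Target ⇒ pristimerin (unit A) + the o-quinone of a B–C catechol; the A/B dioxane is closed last by a hetero-Diels–Alder reaction on the C3=C4 enol.
2. B–C catechol ⇒ 6-oxo-7,8-dihydropristimerol dibenzyl ether (from pristimerin) + the catechol of unit C: o-quinone/silyl enol ether cycloaddition, dehydration to a benzodioxin, α-face hydrogenation (6β,7β-bridge).
3. Unit C (E ring with the CH3/CO2Me carbon next to C18) ⇒ radical bicyclisation closing ring C then ring B onto a cis-fused D/E decalin that carries the aryl-terminated (E)-homoallyl chain.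
4. D/E decalin ⇒ key step: catalytic enantioselective desymmetrising Diels–Alder reaction of the mirror-symmetric dienone methyl 1-methyl-4-oxocyclohexa-2,5-diene-1-carboxylate (ring E, from Birch reductive methylation of methyl benzoate) with a 2-silyloxydiene (ring D).
5. Ring order: E → D → C → B (ring A of unit C is bought as 2,3-dimethoxytoluene); units are then joined C to B, then B to A.

**Assumption:** pristimerin (the methyl ester of celastrol) is bought and used twice, as unit A and as the source of unit B; only unit C, which the SMILES draws with the ester-bearing quaternary carbon at C19, is built de novo.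

**Conventions:** locants and α/β are those of the finished triterpenoid units (9-CH3 = β). In unit C, C19 carries CH3/CO2Me and C20–C22 are CH2. For the bicyclic D/E intermediates the naphthalene locants map as C1 = C19, C2 = C20, C3 = C21, C4 = C22, C4a = C17, C5 = C16, C6 = C15, C7 = C14, C8 = C13, C8a = C18. Primed oxygens (O-2′, O-3′) belong to the catechol or quinone partner.

---

**Step 1**
Reactants: 1 methyl benzoate
Product: 3 methyl 1-methylcyclohexa-2,5-diene-1-carboxylate, via lithium ester dienolate 2 (not isolated)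
Conditions: Li (2.2 equiv), NH3(l)/THF, t-BuOH (1.0 equiv), −78 °C; then MeI, −78 → −33 °C
Reagents that add atoms: iodomethane CI
Why: Birch reductive alkylation: two-electron reduction and para protonation leave the ester-stabilised dienolate 2, which is C-methylated at the ipso carbon, breaking aromaticity and giving a mirror-symmetric 1,4-diene.

**Step 2**
Reactants: 3 methyl 1-methylcyclohexa-2,5-diene-1-carboxylate
Product: 4 methyl 1-methyl-4-oxocyclohexa-2,5-diene-1-carboxylate
Conditions: Rh2(cap)4 (dirhodium tetrakis(caprolactamate), 1 mol %), t-BuOOH (5 equiv), K2CO3, CH2Cl2, 23 °C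
Reagents that add atoms: tert-butyl hydroperoxide CC(C)(C)OO
Why: Catalytic allylic C–H oxidation: the doubly allylic CH2 is the only activated position and is taken to the cross-conjugated dienone, which keeps the mirror plane (C1 is prostereogenic).

**Step 3**
Reactants: 5 pent-1-en-3-one (ethyl vinyl ketone)
Product: 6 (Z)-3-(triisopropylsilyloxy)penta-1,3-diene
Conditions: TIPSOTf, Et3N, Et2O, 0 °C
Reagents that add atoms: triisopropylsilyl triflate CC(C)[Si](OS(=O)(=O)C(F)(F)F)(C(C)C)C(C)C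
Why: Soft enolisation and O-silylation of the ethyl ketone give the cross-conjugated 2-silyloxydiene, the (Z)-enol ether (methyl outward in the s-cis diene) being favoured.

**Step 4 (key step)**
Reactants: 4 methyl 1-methyl-4-oxocyclohexa-2,5-diene-1-carboxylate; 6 (Z)-3-(triisopropylsilyloxy)penta-1,3-diene
Product: 7 cis-fused D/E cycloadduct methyl 1,8-dimethyl-4-oxo-7-(triisopropylsilyloxy)-1,4,4a,5,8,8a-hexahydronaphthalene-1-carboxylate (H-4a H-8a H-8 and 1-CH3 β; 8-CH3 and CO2Me α)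
Conditions: (R)-3,3-diphenyl-1-(2-methylphenyl)tetrahydro-1H,3H-pyrrolo[1,2-c][1,3,2]oxazaborole (C24H24BNO) + HN(SO2CF3)2 (20 mol % each), CH2Cl2, −78 → −40 °C; Et3N quench
Reagents that add atoms: none
Why: Proposed new method: the cationic oxazaborolidine binds the dienone carbonyl and exposes one of the two enantiotopic enone double bonds, so an endo Diels–Alder addition of the 2-silyloxydiene (its nucleophilic C13 terminus bonding to the β-carbon C18), on the face syn to the flat ester and anti to the C19 methyl, breaks the mirror symmetry of 4 and sets C19, C18, C17 and C13 in one step; the antipodal catalyst is used if the sense of induction is opposite (closest known chemistry: oxazaborolidinium-catalysed Diels–Alder reactions of cyclic enones and quinone monoketals with 2-silyloxydienes, and catalytic desymmetrisations of 4,4-disubstituted cyclohexadienones).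

**Step 5**
Reactants: 7 cis-fused D/E cycloadduct
Product: 9 methyl 1,4a,8-trimethyl-4-oxo-7-(triisopropylsilyloxy)-1,4,4a,5,8,8a-hexahydronaphthalene-1-carboxylate (4a-CH3 β; cis-fused), via lithium enolate 8 (not isolated)
Conditions: LiN(i-Pr)2, THF, −78 °C; MeI, −78 → −20 °C
Reagents that add atoms: iodomethane CI
Why: Enolate alkylation: the ring-fusion C17–H is the only enolisable position (C21 is vinylic, C19 quaternary) and the planar enolate 8 is methylated on the convex β-face, cis to H-18, giving the cis-fused angular methyl (C17).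

**Step 6**
Reactants: 9 angular-methyl enone
Product: 11 methyl 1,4a,8-trimethyl-7-(triisopropylsilyloxy)-4-(trifluoromethylsulfonyloxy)-1,2,4a,5,8,8a-hexahydronaphthalene-1-carboxylate, via lithium enolate 10 (not isolated)
Conditions: LiBH(s-Bu)3, THF, −78 °C; then PhNTf2, −78 → 0 °C
Reagents that add atoms: N-phenylbis(trifluoromethanesulfonimide) O=S(=O)(N(c1ccccc1)S(=O)(=O)C(F)(F)F)C(F)(F)F
Why: Conjugate reduction and enolate triflation: the bulky borohydride adds 1,4 to the β-unsubstituted enone (the carbonyl is shielded by quaternary C17) and the regiodefined enolate 10 is O-sulfonylated.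

**Step 7**
Reactants: 11 enol triflate
Product: 13 methyl 1,4a,8-trimethyl-7-oxo-1,2,4a,5,6,7,8,8a-octahydronaphthalene-1-carboxylate (cis-fused; 1-CH3 4a-CH3 H-8a H-8 β; 8-CH3 and CO2Me α), via silyl enol ether 12 (not isolated)
Conditions: Pd(OAc)2 (5 mol %), PPh3, Et3N, HCO2H, DMF, 60 °C; then Bu4NF, AcOH, THF, 0 °C
Reagents that add atoms: none
Why: Palladium-catalysed formate reduction of the enol triflate (oxidative addition to zerovalent palladium, formate decarboxylation to the hydride, reductive elimination) removes the C22 oxygen, and fluoride then cleaves the silyl enol ether with protonation at C15, so C13 is untouched.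

**Step 8**
Reactants: 14 2,3-dimethoxytoluene
Product: 15 1-bromo-3,4-dimethoxy-2-methylbenzene
Conditions: NBS, MeCN, 0 → 23 °C
Reagents that add atoms: N-bromosuccinimide O=C1CCC(=O)N1Br
Why: Electrophilic aromatic bromination para to the unhindered, fully conjugated 3-methoxy group (ortho to the methyl), the 2-methoxy group being twisted out of conjugation.

**Step 9**
Reactants: 16 but-3-yn-1-ol
Product: 18 (E)-3-methylhexa-3,5-dien-1-ol, via vinylalane 17 (not isolated)
Conditions: Me3Al (3 equiv), Cp2ZrCl2 (25 mol %), CH2Cl2, 0 → 23 °C; then CH2=CHBr, Pd(PPh3)4 (3 mol %), ZnCl2, THF, 23 °C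
Reagents that add atoms: trimethylaluminium C[Al](C)C; vinyl bromide C=CBr
Why: Negishi zirconium-catalysed syn-carboalumination of the terminal alkyne followed by palladium-catalysed cross-coupling with retention fixes the (E)-trisubstituted alkene (future C8=C9).

**Step 10**
Reactants: 18 (E)-3-methylhexa-3,5-dien-1-ol; 15 1-bromo-3,4-dimethoxy-2-methylbenzene
Product: 20 (E)-6-(3,4-dimethoxy-2-methylphenyl)-3-methylhex-3-en-1-ol, via alkylborane 19 (not isolated)
Conditions: 9-BBN-H (2.2 equiv), THF, 0 → 23 °C; then 15, Pd(dppf)Cl2 (5 mol %), K3PO4 (aq), DMF, 60 °C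
Reagents that add atoms: none
Why: Anti-Markovnikov hydroboration of the terminal vinyl group of the diene and B-alkyl Suzuki–Miyaura coupling with the aryl bromide join C5–C6 without touching the alkene geometry.

**Step 11**
Reactants: 20 (E)-6-(3,4-dimethoxy-2-methylphenyl)-3-methylhex-3-en-1-ol
Product: 21 (E)-1-(6-iodo-4-methylhex-3-en-1-yl)-3,4-dimethoxy-2-methylbenzene
Conditions: I2, PPh3, imidazole, CH2Cl2, 0 → 23 °C
Reagents that add atoms: iodine II
Why: Appel iodination of the primary alcohol by SN2 displacement of the oxyphosphonium.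

**Step 12**
Reactants: 13 D/E ketone; 21 homoallylic iodide
Product: 23 methyl 8-[(E)-6-(3,4-dimethoxy-2-methylphenyl)-3-methylhex-3-en-1-yl]-1,4a,8-trimethyl-7-oxo-1,2,4a,5,6,7,8,8a-octahydronaphthalene-1-carboxylate (8-CH3 α; side chain β), via potassium enolate 22 (not isolated)
Conditions: KH (1.0 equiv), THF, 0 → 23 °C, 1 h; then 21, DMPU, −20 → 23 °C
Reagents that add atoms: none
Why: Alkylation of the equilibrated tetrasubstituted potassium enolate: A(1,3) strain with the C13 methyl forces the C18–C19 bond pseudoaxial (α), so the iodide is attacked anti to it on the β face, placing the chain β and leaving the methyl α at the new quaternary C13.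

**Step 13**
Reactants: 23 alkylated ketone
Product: 24 methyl 8-[(E)-6-(3,4-dimethoxy-2-methylphenyl)-3-methylhex-3-en-1-yl]-1,4a,8-trimethyl-7-methylidene-1,2,4a,5,6,7,8,8a-octahydronaphthalene-1-carboxylate
Conditions: Ph3PCH3Br, KOt-Bu, toluene, 90 °C
Reagents that add atoms: methyltriphenylphosphonium bromide C[P+](c1ccccc1)(c1ccccc1)c1ccccc1.[Br-]
Why: Wittig methylenation of the hindered C14 ketone with the small, salt-free ylide at elevated temperature; the neopentyl ester is non-enolisable and too hindered to react.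

**Step 14**
Reactants: 24 exocyclic alkene
Product: 25 unit C dimethyl ether with a C21=C22 bond (pentacycle; 8α-H 9β-CH3 13α-CH3 14β-CH3 17β-CH3 18β-H 19β-CH3 19α-CO2Me)
Conditions: [N,N′-bis(3,5-di-tert-butylsalicylidene)-1,2-cyclohexanediaminato]cobalt (C36H52CoN2O2, divalent cobalt, 5 mol %), N-fluoro-2,4,6-trimethylpyridinium tetrafluoroborate (2 equiv), PhSiH3 (2 equiv), (CF3)2CHOH/CH2Cl2, 0 → 23 °C
Reagents that add atoms: none
Why: Hydrogen-atom-transfer-initiated radical–polar crossover bicyclisation: a trivalent cobalt hydride delivers H• to the exocyclic methylene (making the C14 methyl and a tertiary C14 radical), which adds 6-endo to the (E)-alkene through a chair–chair transition state with the tether equatorial (14β-CH3, 8α-H), and the resulting C9 radical is captured by the arene para to OMe and rearomatised by oxidation (9β-CH3, trans-anti-trans backbone).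

**Step 15**
Reactants: 25 unit C dimethyl ether
Product: 26 unit C catechol with a C21=C22 bond
Conditions: BBr3 (3 equiv), CH2Cl2, −78 → 0 °C; H2O
Reagents that add atoms: none
Why: Lewis-acid O-demethylation of both aryl methyl ethers; the neopentyl methyl ester and the disubstituted alkene survive at low temperature.

**Step 16**
Reactants: 27 pristimerin
Product: 29 pristimerol 2,3-dibenzyl ether, via pristimerol 28 (not isolated)
Conditions: Na2S2O4, K2CO3, BnBr, Bu4NBr (cat.), DMF/H2O, 23 → 50 °C, Ar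
Reagents that add atoms: benzyl bromide BrCc1ccccc1
Why: Dithionite reduces the quinone methide to the aromatic catechol 28, and in situ Williamson O-benzylation stops re-oxidation.

**Step 17**
Reactants: 29 pristimerol 2,3-dibenzyl ether
Product: 30 6-oxopristimerol 2,3-dibenzyl ether (aryl enone C6=O; C7=C8)
Conditions: DDQ (2.2 equiv), 1,4-dioxane/H2O (9:1), 23 °C
Reagents that add atoms: water O
Why: DDQ abstracts hydride from the benzylic and allylic C6 position (para to an alkoxy group), water captures the cation, and a second oxidation gives the aryl enone.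

**Step 18**
Reactants: 30 6-oxopristimerol 2,3-dibenzyl ether
Product: 31 7,8-dihydro-6-oxopristimerol 2,3-dibenzyl ether (8α-H)
Conditions: SmI2 (2.5 equiv), HMPA, MeOH (2 equiv), THF, −78 → 0 °C
Reagents that add atoms: none
Why: Single-electron conjugate reduction of the aryl enone by divalent samarium: the β-carbon C8 is protonated on the α face (the β face is blocked by the 9β- and 14β-methyl groups), giving the trans B/C fusion irreversibly.

**Step 19**
Reactants: 31 unit B 6-ketone; 26 unit C catechol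
Product: 35 B–C benzodioxin (unit B C6=C7; C6–O-2′ and C7–O-3′ bonds to unit C), via silyl enol ether 32 (not isolated), via o-quinone 33 (not isolated), via cycloadduct 34 (not isolated)
Conditions: 31: TMSOTf, Et3N, CH2Cl2, 0 °C; 26: Ag2O, MgSO4, CH2Cl2, 0 °C, filter; combine, −20 → 23 °C; then TsOH·H2O (10 mol %), toluene, 60 °C
Reagents that add atoms: none
Why: Inverse-electron-demand hetero-Diels–Alder reaction of the o-quinone with the silyl enol ether: the nucleophilic C7 bonds to O-3′ (the oxygen next to the C-methyl, leaving the developing phenolate on the less hindered O-2′, which then closes on C6 — the same polarity pattern as both dioxane bridges of the target), and acid-catalysed loss of silanol gives the benzodioxin, erasing the C6/C7 configuration for the next step.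

**Step 20**
Reactants: 35 B–C benzodioxin
Product: 36 B–C catechol (unit B 2,3-diol; cis 6β,7β-dioxy bridge with 6α-H 7α-H 8α-H; unit C ring E saturated)
Conditions: H2 (5 bar), Pd/C (10 %), EtOAc/AcOH (10:1), 23 °C; handled under Ar
Reagents that add atoms: none
Why: Heterogeneous syn-hydrogenation adds H2 to the benzodioxin C6=C7 bond from the α face (the β face is screened by the axial 9β-methyl group 1,3 to C7), giving 6α-H/7α-H and so the cis 6β,7β bridge, while both benzyl ethers are hydrogenolysed and the ring-E alkene of unit C is saturated.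

**Step 21**
Reactants: 36 B–C catechol; 27 pristimerin
Product: 38 target trimer CNP0039487.1, via o-quinone 37 (not isolated)
Conditions: Ag2O, 4 Å MS, CH2Cl2, 0 °C, filter; then 27 (3 equiv), CH2Cl2, 23 → 40 °C, dark, Ar
Reagents that add atoms: none
Why: Oxidation to the o-quinone and inverse-electron-demand hetero-Diels–Alder addition to the C3=C4 enol of pristimerin: the nucleophilic enol carbon C4 bonds to O-3′ and C3 becomes the hemiketal bonded to O-2′, on the α face of the planar quinone methide because the 9β- and 14β-methyl groups screen the β face, which sets C3 (β-OH) and C4 (β-CH3).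

---

**Compound list**

1 | methyl benzoate | COC(=O)c1ccccc1 | starting material
2 | lithium (cyclohexa-2,5-dien-1-ylidene)(methoxy)methanolate | [Li]OC(OC)=C1C=CCC=C1 | intermediate
3 | methyl 1-methylcyclohexa-2,5-diene-1-carboxylate | COC(=O)C1(C)C=CCC=C1 | intermediate
4 | methyl 1-methyl-4-oxocyclohexa-2,5-diene-1-carboxylate | COC(=O)C1(C)C=CC(=O)C=C1 | intermediate
5 | pent-1-en-3-one (ethyl vinyl ketone) | CCC(=O)C=C | starting material
6 | (Z)-3-(triisopropylsilyloxy)penta-1,3-diene | C/C=C(\O[Si](C(C)C)(C(C)C)C(C)C)C=C | intermediate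
7 | methyl 1,8-dimethyl-4-oxo-7-(triisopropylsilyloxy)-1,4,4a,5,8,8a-hexahydronaphthalene-1-carboxylate, cis-fused; H-4a, H-8a, H-8 and 1-CH3 β; 8-CH3 and CO2Me α | C[C@H]1C(O[Si](C(C)C)(C(C)C)C(C)C)=CC[C@H]2C(=O)C=C[C@@](C)(C(=O)OC)[C@@H]12 | intermediate
8 | lithium enolate of 7 (C4a=C4–OLi) | C[C@H]1C(O[Si](C(C)C)(C(C)C)C(C)C)=CCC2=C(O[Li])C=C[C@@](C)(C(=O)OC)[C@@H]12 | intermediate
9 | methyl 1,4a,8-trimethyl-4-oxo-7-(triisopropylsilyloxy)-1,4,4a,5,8,8a-hexahydronaphthalene-1-carboxylate, cis-fused; 4a-CH3 β | C[C@H]1C(O[Si](C(C)C)(C(C)C)C(C)C)=CC[C@@]2(C)C(=O)C=C[C@@](C)(C(=O)OC)[C@@H]12 | intermediate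
10 | lithium enolate (C4(OLi)=C3) from conjugate reduction of 9 | C[C@H]1C(O[Si](C(C)C)(C(C)C)C(C)C)=CC[C@@]2(C)C(O[Li])=CC[C@@](C)(C(=O)OC)[C@@H]12 | intermediate
11 | methyl 1,4a,8-trimethyl-7-(triisopropylsilyloxy)-4-(trifluoromethylsulfonyloxy)-1,2,4a,5,8,8a-hexahydronaphthalene-1-carboxylate | C[C@H]1C(O[Si](C(C)C)(C(C)C)C(C)C)=CC[C@@]2(C)C(OS(=O)(=O)C(F)(F)F)=CC[C@@](C)(C(=O)OC)[C@@H]12 | intermediate
12 | methyl 1,4a,8-trimethyl-7-(triisopropylsilyloxy)-1,2,4a,5,8,8a-hexahydronaphthalene-1-carboxylate | C[C@H]1C(O[Si](C(C)C)(C(C)C)C(C)C)=CC[C@@]2(C)C=CC[C@@](C)(C(=O)OC)[C@@H]12 | intermediate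
13 | methyl 1,4a,8-trimethyl-7-oxo-1,2,4a,5,6,7,8,8a-octahydronaphthalene-1-carboxylate, cis-fused; 1-CH3, 4a-CH3, H-8a, H-8 β; 8-CH3 and CO2Me α | C[C@H]1C(=O)CC[C@@]2(C)C=CC[C@@](C)(C(=O)OC)[C@@H]12 | intermediate
14 | 2,3-dimethoxytoluene | COc1cccc(C)c1OC | starting material
15 | 1-bromo-3,4-dimethoxy-2-methylbenzene | Brc1ccc(OC)c(OC)c1C | intermediate
16 | but-3-yn-1-ol | OCCC#C | starting material
17 | (E)-vinylalane: dimethylaluminium alkoxide of 4-(dimethylalumanyl)-3-methylbut-3-en-1-ol | C[Al](C)/C=C(\C)CCO[Al](C)C | intermediate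
18 | (E)-3-methylhexa-3,5-dien-1-ol | OCC/C(C)=C/C=C | intermediate
19 | B-[(E)-6-(9-BBN-oxy)-4-methylhex-3-en-1-yl]-9-borabicyclo[3.3.1]nonane | C(C/C(C)=C/CCB1C2CCCC1CCC2)OB1C2CCCC1CCC2 | intermediate
20 | (E)-6-(3,4-dimethoxy-2-methylphenyl)-3-methylhex-3-en-1-ol | OCC/C(C)=C/CCc1ccc(OC)c(OC)c1C | intermediate
21 | (E)-1-(6-iodo-4-methylhex-3-en-1-yl)-3,4-dimethoxy-2-methylbenzene | ICC/C(C)=C/CCc1ccc(OC)c(OC)c1C | intermediate
22 | potassium enolate of 13 (C7(OK)=C8) | CC1=C(O[K])CC[C@@]2(C)C=CC[C@@](C)(C(=O)OC)[C@@H]12 | intermediate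
23 | methyl 8-[(E)-6-(3,4-dimethoxy-2-methylphenyl)-3-methylhex-3-en-1-yl]-1,4a,8-trimethyl-7-oxo-1,2,4a,5,6,7,8,8a-octahydronaphthalene-1-carboxylate; 8-CH3 α, side chain β | C[C@@]1(CC/C(C)=C/CCc3ccc(OC)c(OC)c3C)C(=O)CC[C@@]2(C)C=CC[C@@](C)(C(=O)OC)[C@@H]12 | intermediate
24 | 7-methylidene analogue of 23 | C[C@@]1(CC/C(C)=C/CCc3ccc(OC)c(OC)c3C)C(=C)CC[C@@]2(C)C=CC[C@@](C)(C(=O)OC)[C@@H]12 | intermediate
25 | unit C dimethyl ether, 21,22-ene: pentacycle with aromatic ring A (2,3-OMe, 4-CH3), 8α-H, 9β-CH3, 13α-CH3, 14β-CH3, 17β-CH3, 18β-H, C19 (β-CH3, α-CO2Me) next to C18, C21=C22 | COc1cc2c(c(C)c1OC)CC[C@H]3[C@@]2(C)CC[C@@]4(C)[C@H]5[C@](C)(C=CC[C@@]5(C)C(=O)OC)CC[C@]34C | intermediate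
26 | unit C catechol, 21,22-ene (2,3-diol of 25) | Oc1cc2c(c(C)c1O)CC[C@H]3[C@@]2(C)CC[C@@]4(C)[C@H]5[C@](C)(C=CC[C@@]5(C)C(=O)OC)CC[C@]34C | intermediate
27 | pristimerin | COC(=O)[C@]1(C)CC[C@]2(C)CC[C@]3(C)C4=CC=C5C(=CC(=O)C(O)=C5C)[C@]4(C)CC[C@@]3(C)[C@@H]2C1 | starting material
28 | pristimerol (2,3-dihydroxy, aromatic ring A, C6H2, C7=C8) | COC(=O)[C@]1(C)CC[C@]2(C)CC[C@]3(C)C4=CCc5c(C)c(O)c(O)cc5[C@]4(C)CC[C@@]3(C)[C@@H]2C1 | intermediate
29 | pristimerol 2,3-dibenzyl ether | COC(=O)[C@]1(C)CC[C@]2(C)CC[C@]3(C)C4=CCc5c(C)c(OCc6ccccc6)c(OCc6ccccc6)cc5[C@]4(C)CC[C@@]3(C)[C@@H]2C1 | intermediate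
30 | 6-oxopristimerol 2,3-dibenzyl ether | COC(=O)[C@]1(C)CC[C@]2(C)CC[C@]3(C)C4=CC(=O)c5c(C)c(OCc6ccccc6)c(OCc6ccccc6)cc5[C@]4(C)CC[C@@]3(C)[C@@H]2C1 | intermediate
31 | 7,8-dihydro-6-oxopristimerol 2,3-dibenzyl ether, 8α-H | COC(=O)[C@]1(C)CC[C@]2(C)CC[C@]3(C)[C@H]4CC(=O)c5c(C)c(OCc6ccccc6)c(OCc6ccccc6)cc5[C@]4(C)CC[C@@]3(C)[C@@H]2C1 | intermediate
32 | 6-(trimethylsilyloxy)-6-ene (silyl enol ether) of 31 | COC(=O)[C@]1(C)CC[C@]2(C)CC[C@]3(C)[C@H]4C=C(O[Si](C)(C)C)c5c(C)c(OCc6ccccc6)c(OCc6ccccc6)cc5[C@]4(C)CC[C@@]3(C)[C@@H]2C1 | intermediate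
33 | o-quinone of 26 (2,3-dione; C1=C10, C4=C5) | O=C1C=C2C(=C(C)C1=O)CC[C@H]3[C@@]2(C)CC[C@@]4(C)[C@H]5[C@](C)(C=CC[C@@]5(C)C(=O)OC)CC[C@]34C | intermediate
34 | cycloadduct: unit B (dibenzyl ether) with 6β-OSiMe3, 6α-O-2′ and 7α-O-3′ bonds (7β-H) to unit C | c1ccccc1COc2cc3c(c(C)c2OCc1ccccc1)[C@@]4(O[Si](C)(C)C)Oc5cc6c(c(C)c5O[C@H]4[C@H]1[C@@]3(C)CC[C@@]2(C)[C@@H]5C[C@](C)(C(=O)OC)CC[C@]5(C)CC[C@]12C)CC[C@H]1[C@@]6(C)CC[C@@]2(C)[C@H]3[C@](C)(C=CC[C@@]3(C)C(=O)OC)CC[C@]12C | intermediate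
35 | B–C benzodioxin: unit B (2,3-dibenzyl ether, 8α-H, C6=C7) joined C6–O–C2′ and C7–O–C3′ to unit C (21,22-ene) | c1ccccc1COc2cc3c(c(C)c2OCc1ccccc1)C=4Oc5cc6c(c(C)c5OC4[C@H]1[C@@]3(C)CC[C@@]2(C)[C@@H]5C[C@](C)(C(=O)OC)CC[C@]5(C)CC[C@]12C)CC[C@H]1[C@@]6(C)CC[C@@]2(C)[C@H]3[C@](C)(C=CC[C@@]3(C)C(=O)OC)CC[C@]12C | intermediate
36 | B–C catechol: unit B 2,3-diol, cis 6β,7β-dioxy bridge (6α-H, 7α-H, 8α-H) to O-2′/O-3′ of saturated unit C | Oc1cc2c(c(C)c1O)[C@@H]3Oc4cc5c(c(C)c4O[C@@H]3[C@H]6[C@@]2(C)CC[C@@]7(C)[C@@H]8C[C@](C)(C(=O)OC)CC[C@]8(C)CC[C@]67C)CC[C@H]1[C@@]5(C)CC[C@@]2(C)[C@H]3[C@](C)(CCC[C@@]3(C)C(=O)OC)CC[C@]12C | intermediate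
37 | o-quinone of 36 (unit B ring A 2,3-dione) | O=C1C=C2C(=C(C)C1=O)[C@@H]3Oc4cc5c(c(C)c4O[C@@H]3[C@H]6[C@@]2(C)CC[C@@]7(C)[C@@H]8C[C@](C)(C(=O)OC)CC[C@]8(C)CC[C@]67C)CC[C@H]1[C@@]5(C)CC[C@@]2(C)[C@H]3[C@](C)(CCC[C@@]3(C)C(=O)OC)CC[C@]12C | intermediate
38 | CNP0039487.1: unit A (3β-OH, 4β-CH3, 3α,4α-dioxy) bridged to O-2/O-3 of unit B, which is bridged 6β,7β to O-2/O-3 of unit C | COC(=O)[C@]1(C)CC[C@]2(C)CC[C@]3(C)C4=CC=C5C(=CC(=O)[C@@]6(O)Oc7cc8c(c(C)c7O[C@@]56C)[C@@H]5Oc6cc7c(c(C)c6O[C@@H]5[C@H]5[C@@]8(C)CC[C@@]6(C)[C@@H]8C[C@](C)(C(=O)OC)CC[C@]8(C)CC[C@]56C)CC[C@H]5[C@@]7(C)CC[C@@]6(C)[C@H]7[C@](C)(CCC[C@@]7(C)C(=O)OC)CC[C@]56C)[C@]4(C)CC[C@@]3(C)[C@@H]2C1 | target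

---

**Totals**
Total steps: 21. Longest linear sequence: 13 steps (1, 2, 4, 5, 6, 7, 12, 13, 14, 15, 19, 20, 21).

**Three steps most likely to fail**

Step 4 (enantio- and face-selectivity of the desymmetrising cycloaddition). The fallback sets out from 4 (with 5) and returns at 13. Ring D is closed by amine catalysis instead of a preformed diene and Lewis acid: 4 and ethyl vinyl ketone 5 with 9-amino-9-deoxy-epi-quinine or 9-amino-9-deoxy-epi-quinidine (one pseudoenantiomer, selected for the drawn configuration of F1) and salicylic acid (toluene, 40 °C) react through the cross-conjugated 2-aminodiene in a desymmetrising double Michael (formal [4+2]) reaction to give the diketone F1. Ethylene glycol with TsOH ketalises only the saturated C14 ketone (the enone carbonyl is conjugated and hindered) to give the dioxolane F2. LiN(i-Pr)2 and MeI give the angular-methyl enone F3, and LiBH(s-Bu)3 followed by PhNTf2 gives the enol triflate F4. Pd(OAc)2/PPh3/Et3N/HCO2H reduces it to the alkene ketal F5, and aqueous HCl in THF releases ketone 13.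

Step 14 (initiation at a hindered alkene and the trans-anti-trans outcome of the radical bicyclisation). The fallback sets out from 23 and returns at 25. MeMgBr with CeCl3 (THF, −78 °C) adds to the C14 ketone to give the tertiary carbinol F6 (C14 epimers, inconsequential). SnCl4 (CH2Cl2, −78 °C) ionises it, so that a cationic, Friedel–Crafts-terminated polyene bicyclisation delivers 25 through the same chair–chair arrangement.

Step 21 (reactivity, regio- and face-selectivity of the last cycloaddition with the free enol). The fallback sets out from 27 and 36 and returns at 38. Pristimerin is converted with TBSOTf and 2,6-lutidine into its 3-O-silyl enol ether F7, a more electron-rich and non-acidic dienophile. The o-quinone 37 (from 36 with Ag2O) adds to it to give the silyl ketal cycloadduct F8, and Bu4NF/AcOH removes the silyl group to unveil the C3 hemiketal of 38.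

**Further compounds**

F1 | step 4 | methyl 1,8-dimethyl-4,7-dioxo-1,4,4a,5,6,7,8,8a-octahydronaphthalene-1-carboxylate (cis-fused diketone, same configuration as 7) | C[C@H]1C(=O)CC[C@H]2C(=O)C=C[C@@](C)(C(=O)OC)[C@@H]12
F2 | step 4 | 7,7-ethylenedioxy ketal of F1 | C[C@H]1C2(OCCO2)CC[C@H]3C(=O)C=C[C@@](C)(C(=O)OC)[C@@H]13
F3 | step 4 | 4a-methyl (β) derivative of F2 | C[C@H]1C2(OCCO2)CC[C@@]3(C)C(=O)C=C[C@@](C)(C(=O)OC)[C@@H]13
F4 | step 4 | C4 enol triflate from conjugate reduction of F3 | C[C@H]1C2(OCCO2)CC[C@@]3(C)C(OS(=O)(=O)C(F)(F)F)=CC[C@@](C)(C(=O)OC)[C@@H]13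
F5 | step 4 | 7,7-ethylenedioxy ketal of 13 | C[C@H]1C2(OCCO2)CC[C@@]3(C)C=CC[C@@](C)(C(=O)OC)[C@@H]13
F6 | step 14 | 7-hydroxy-7-methyl carbinol from 23 (C14 epimers) | C[C@@]1(CC/C(C)=C/CCc3ccc(OC)c(OC)c3C)C(C)(O)CC[C@@]2(C)C=CC[C@@](C)(C(=O)OC)[C@@H]12
F7 | step 21 | 3-O-(tert-butyldimethylsilyl)pristimerin | COC(=O)[C@]1(C)CC[C@]2(C)CC[C@]3(C)C4=CC=C5C(=CC(=O)C(O[Si](C)(C)C(C)(C)C)=C5C)[C@]4(C)CC[C@@]3(C)[C@@H]2C1
F8 | step 21 | 3-O-(tert-butyldimethylsilyl) ether of 38 | COC(=O)[C@]1(C)CC[C@]2(C)CC[C@]3(C)C4=CC=C5C(=CC(=O)[C@@]6(O[Si](C)(C)C(C)(C)C)Oc7cc8c(c(C)c7O[C@@]56C)[C@@H]5Oc6cc7c(c(C)c6O[C@@H]5[C@H]5[C@@]8(C)CC[C@@]6(C)[C@@H]8C[C@](C)(C(=O)OC)CC[C@]8(C)CC[C@]56C)CC[C@H]5[C@@]7(C)CC[C@@]6(C)[C@H]7[C@](C)(CCC[C@@]7(C)C(=O)OC)CC[C@]56C)[C@]4(C)CC[C@@]3(C)[C@@H]2C1
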